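Late in the hour, how much can this flask still hold in solution, and how much must stand as crystals?

substrate 34 mM; time 1.0 h

    crystals ⇌ target, rate k1*(cs1 - [target]) while solid is left; crystals form when [target] > cs1 (cs1 = 0.47 mM, k1 = 0.055 s⁻¹)
    substrate ⇌ dormant form (K2 = 4.7, k2 = 0.0048 s⁻¹)
    substrate + substrate ⇌ target (K3 = 360 M⁻¹, k3 = 0.11 M⁻¹ s⁻¹)
    target ⇌ isomer of the product (K4 = 1.7, k4 = 0.0054 s⁻¹)

- percentages count the substrate that a species holds: one target or crystals or isomer of the product counts as two
- target is meant together with its crystals
- two of one species on the left: rate k times its square, two consumed each time
- solid, in amounts per volume of the solution: crystals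
- run time (flask): 1.0 h

- the target standing at 1.0 h, as a percentage of the substrate charged
- the isomer of the product standing at 1.0 h, as a percentage of the substrate charged

Turn the question round: what would put the isomer of the product ahead of the target? Without crystals the two share the solution, with the isomer ahead by the factor K = 1.7. Crystals form once dissolved target passes its solubility S = 0.47 mM. With crystals standing, dissolved target stays near S and the isomer near KS, so that outcome needs the crystals to stay below (K−1)S = 0.329 mM. With a charge c = 34 mM and two substrate in each target, R = 2(1+K)S/c comes to 7.46%: the room, the share of the charge that target and isomer can hold dissolved together.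

How soon is it filled? That takes 2.54 mM of substrate, and the step to target starts by using 0.254 mM s⁻¹. Replace the falling curve by a mean, substrate at half the charge, which brings the rate down to a quarter of its start, and filling takes 39.9 s. Even at their starting rates, both routes together need 40.7 s to bring substrate down that far, so this mean errs on the slow side. The filling time is far shorter than the 1.0 h of the run, and so is the forward half-life of target going to isomer, 2.1 min. I therefore expect crystals and an isomer share of 2KS/c = 4.70%. My reckoning stops there, because the target's share depends on the dormant form, which I did not follow.

The forecast gave 50.2% target and 4.8% isomer, noting "The isomer relaxes in about 5 min". The flask gives 51.1% target and 4.80% isomer.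

In this flask, target and isomer together hold 55.9% after 1.0 h, more than the room of 7.46%, and crystals hold 48.3%. The neighbour charged with 8.5 mM has a room of 29.9% and holds 21.3% in the two, less than its room, with crystals at 0% and the isomer's 13.3% above the target's 7.96%; the two hold the same at a charge of 11.7 mM.

All constants are assumed; the rest is arithmetic.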